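**Plan**

- Retrosynthesis: after the O–Si bond, both bonds to the ring C ketone carbon C12 are cut (C12–C13 to furan C3 and C12–C11), so C12 goes back to CO. This is possible because C12 lies between a furan carbon that can carry bromine and a CH2 (C11) on the quaternary, methyl-bearing C9, so the alkyl partner has no β-hydrogen.
- Further cuts: C1–C16 (bromofuran onto ring A), then C5–C10 and C3–C4 together with the C3–O bridge (furan Diels–Alder and bridge opening), C5–C6 (enolate coupling with the bromobutenolide), C8–C9 (Ireland–Claisen).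
- Forward: an acyclic furyl chain is built from 2-acetylfuran; rings A and B form together in the intramolecular cycloaddition (the lactone comes with the butenolide); the bromofuran is added at C1; C7 and C11 are adjusted; ring C closes last.
- Stereochemistry: one Corey–Bakshi–Shibata reduction; its carbinol centre is passed to C8 and C9 in the Ireland–Claisen chair; C8/C9 steer the cycloaddition face (C5, C10, trans fusion); C7 comes from hydride attack away from axial C19/C20; C1 comes from aryl delivery by the C10 alkoxide.

Key step: step 16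

Remark on labels: C1 = CH bearing the furan, C2 = CH2, C3=C4 = ring alkene, C5 = quaternary carbon bearing C19H2–O and C6, C7 = CH–OAc, C8 = CH–CH3 (C17), C9 = quaternary carbon with methyl C20 and C11H2, C10 = C–OH, C12 = ketone, C13/C16 = furan C3/C2, C18 = lactone C=O. Ring A = C1–C5, C10; ring B = C5–C10; ring C = C1, C10, C9, C11, C12, C13, C16. α is the decalin face carrying C19, C20, C17 and the C7 oxygen; β is the face carrying the C10 oxygen, C11 and the C1 furyl group. The enantiomer is taken as written in the target SMILES.

**Route**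

Step 1
Reactants: 1 2-acetylfuran; 2 diethyl [2-(methoxy(methyl)amino)-2-oxoethyl]phosphonate
Product: 3 (E)-3-(furan-2-yl)-N-methoxy-N-methylbut-2-enamide
Conditions: NaH, THF, 0 °C → reflux
Reagents that add atoms: none
Why: Horner–Wadsworth–Emmons olefination of the methyl ketone, in which the stabilised phosphonate anion should favour the E alkene (furyl trans to the carbonyl), the minor Z isomer being removed by chromatography.

Step 2
Reactants: 3 (E)-3-(furan-2-yl)-N-methoxy-N-methylbut-2-enamide
Product: 4 (E)-4-(furan-2-yl)pent-3-en-2-one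
Conditions: MeMgBr, THF, 0 °C; aq. NH4Cl
Reagents that add atoms: methylmagnesium bromide, C[Mg]Br
Why: Weinreb ketone synthesis, where the magnesium chelate of the N-methoxy-N-methylamide collapses to the ketone only on work-up, so no tertiary alcohol should form.

Step 3
Reactants: 4 (E)-4-(furan-2-yl)pent-3-en-2-one
Product: 5 (R,E)-4-(furan-2-yl)pent-3-en-2-ol
Conditions: (S)-1-methyl-3,3-diphenyl-tetrahydro-1H,3H-pyrrolo[1,2-c][1,3,2]oxazaborole (10 mol%), BH3·SMe2, THF, −30 °C; MeOH
Reagents that add atoms: none
Why: Corey–Bakshi–Shibata reduction, in which the alkenyl group acts as the large and the methyl as the small substituent, so the (S)-catalyst should give the (R)-carbinol, the only stereocentre set by a chiral reagent.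

Step 4
Reactants: 5 (R,E)-4-(furan-2-yl)pent-3-en-2-ol
Product: 6 (R,E)-4-(furan-2-yl)pent-3-en-2-yl propanoate
Conditions: (EtCO)2O, Et3N, 4-(dimethylamino)pyridine (cat.), CH2Cl2, 0 °C
Reagents that add atoms: propanoic anhydride, CCC(=O)OC(=O)CC
Why: nucleophile-catalysed acylation of a secondary alcohol under basic conditions, which avoid ionisation of the furyl-conjugated allylic system.

Step 5
Reactants: 6 (R,E)-4-(furan-2-yl)pent-3-en-2-yl propanoate
Product: 9 (2S,3S,E)-3-(furan-2-yl)-2,3-dimethylhex-4-enoic acid, via silyl ketene acetal 7 (not isolated), via trimethylsilyl ester 8 (not isolated)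
Conditions: LiN(i-Pr)2, THF, −78 °C; Me3SiCl, −78 → 50 °C; aq. HCl
Reagents that add atoms: none
Why: Ireland–Claisen rearrangement, in which kinetic enolisation in THF gives the ketene acetal with its methyl cis to the allyloxy oxygen and the chair transition state with the carbinol methyl equatorial passes the (R) centre on to C9 (quaternary) and C8, leaving an E propenyl group.

Step 6
Reactants: 9 (2S,3S,E)-3-(furan-2-yl)-2,3-dimethylhex-4-enoic acid
Product: 10 (3S,4S,E)-4-(furan-2-yl)-3,4-dimethylhept-5-en-2-one
Conditions: MeLi (2.2 equiv), Et2O, 0 → 25 °C; poured into aq. NH4Cl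
Reagents that add atoms: methyllithium, [Li]C
Why: ketone synthesis from a lithium carboxylate and an organolithium, where the dilithium gem-diolate releases the methyl ketone only on hydrolysis, so over-addition and epimerisation at C8 should be avoided.

Step 7
Reactants: 10 (3S,4S,E)-4-(furan-2-yl)-3,4-dimethylhept-5-en-2-one; 11 4-bromofuran-2(5H)-one
Product: 13 4-[(3S,4S,E)-4-(furan-2-yl)-3,4-dimethyl-2-oxohept-5-en-1-yl]furan-2(5H)-one, via silyl enol ether 12 (not isolated)
Conditions: LiN(i-Pr)2, THF, −78 °C; Me3SiCl; then 11, Bu3SnF, PdCl2[P(o-tolyl)3]2 (3 mol%), toluene, 80 °C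
Reagents that add atoms: none
Why: kinetic deprotonation at the methyl group (C6) fixes the enolate regiochemistry, and palladium-catalysed α-alkenylation of the silyl enol ether through its tin enolate should join C6 to the β-carbon of the bromobutenolide (C5) under neutral conditions that spare the acidic C6 and C8 positions.

Step 8
Reactants: 13 4-[(3S,4S,E)-4-(furan-2-yl)-3,4-dimethyl-2-oxohept-5-en-1-yl]furan-2(5H)-one
Product: 15 10β-hydroxy-7-oxo dienolide (ring A 1,3-diene), via oxa-bridged cycloadduct 14 (not isolated)
Conditions: CH2Cl2, 13 kbar, 25 °C; then 1,8-diazabicyclo[5.4.0]undec-7-ene (0.3 equiv), CH2Cl2, 0 → 25 °C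
Reagents that add atoms: none
Why: intramolecular Diels–Alder reaction of the furan with the butenolide, helped by pressure to join the two fully substituted carbons C5 and C10; the tether lies exo and the lactone endo so that C10–O and C19 become trans (trans ring fusion), the chair-like tether with the C8 methyl equatorial selects the face that gives the required C5 and C10 centres, and E1cB opening of the oxygen bridge from C4 then gives the dienoate and the tertiary alcohol irreversibly.

Step 9
Reactants: 15 10β-hydroxy-7-oxo dienolide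
Product: 16 7α,10β-dihydroxy dienolide
Conditions: NaBH4, CeCl3·7H2O, MeOH/CH2Cl2, −40 → 0 °C
Reagents that add atoms: none
Why: Luche reduction of the ring B ketone, in which hydride should enter from the β face because the α face is blocked by the axial C19 and C20 carbons (as in 11-oxo steroids), giving the axial 7α-alcohol and leaving the conjugated lactone untouched.

Step 10
Reactants: 16 7α,10β-dihydroxy dienolide; 17 3-bromofuran
Product: 20 1β-(3-bromofuran-2-yl)-7α,10β-dihydroxy enolide, via furylmagnesium chloride 18 (not isolated), via deconjugated lactone 19 (not isolated)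
Conditions: 17, (2,2,6,6-tetramethylpiperidin-1-yl)MgCl·LiCl, THF, −30 °C; 16, t-BuMgCl (2.1 equiv), THF, −78 °C; combine, −78 → −10 °C; AcOH; then 1,8-diazabicyclo[5.4.0]undec-7-ene (cat.), CH2Cl2, 25 °C
Reagents that add atoms: none
Why: Proposed new method: the C10 magnesium alkoxide should bind the furyl Grignard reagent and hand the aryl group through a five-membered transition state to the neighbouring δ-carbon C1 of the dienoate on the β face, which sets C1 cis to the C10 oxygen, after which the magnesium dienolate is protonated and base moves the alkene into conjugation (C3=C4); the closest known reaction type is the alkoxide-directed conjugate addition of Grignard reagents to γ-hydroxy enones, quinol alkoxides and γ-hydroxy alkenenitriles, extended here from 1,4- to 1,6-addition.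

Step 11
Reactants: 20 1β-(3-bromofuran-2-yl)-7α,10β-dihydroxy enolide
Product: 21 7α-acetate
Conditions: Ac2O, 4-(dimethylamino)pyridine, Et3N, CH2Cl2, 40 °C
Reagents that add atoms: acetic anhydride, CC(=O)OC(C)=O
Why: nucleophile-catalysed acetylation of the secondary axial alcohol, while the tertiary C10 hydroxyl flanked by two quaternary carbons should not react.

Step 12
Reactants: 21 7α-acetate
Product: 22 10β-trimethylsilyl ether
Conditions: Me3SiOSO2CF3, 2,6-lutidine, CH2Cl2, −40 → 0 °C
Reagents that add atoms: trimethylsilyl trifluoromethanesulfonate, C[Si](C)(C)OS(=O)(=O)C(F)(F)F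
Why: silylation of a hindered tertiary alcohol with a silyl triflate and a hindered base, giving an ether that should prevent oxetane formation in step 15 and protonolysis of the organozinc in step 16.

Step 13
Reactants: 22 10β-trimethylsilyl ether
Product: 24 C11 aldehyde, via vicinal diol 23 (not isolated)
Conditions: OsO4 (2 mol%), NaIO4, 2,6-lutidine, 1,4-dioxane/H2O, 25 °C
Reagents that add atoms: osmium tetroxide, O=[Os](=O)(=O)=O; sodium periodate, [Na+].[O-][I](=O)(=O)=O
Why: Lemieux–Johnson oxidation, in which OsO4 should dihydroxylate the electron-rich propenyl group in preference to the conjugated lactone alkene and the bromofuran, and periodate cleaves the diol to a neopentyl aldehyde that has no α-hydrogen.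

Step 14
Reactants: 24 C11 aldehyde
Product: 25 C11 primary alcohol
Conditions: NaBH4, EtOH/THF, 0 °C
Reagents that add atoms: none
Why: chemoselective borohydride reduction, the aldehyde reacting far faster than the acetate or the conjugated lactone.

Step 15
Reactants: 25 C11 primary alcohol
Product: 26 C11 neopentyl iodide
Conditions: I2, PPh3, imidazole, toluene, 70 °C
Reagents that add atoms: iodine, II
Why: Appel-type iodination, in which iodide displaces the alkoxyphosphonium group at the neopentyl carbon on heating, with no β-hydrogen to eliminate and no cation to rearrange.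

Step 16
Reactants: 26 C11 neopentyl iodide
Product: 28 trimethylsilyl ether of the target, via alkylzinc iodide 27 (not isolated)
Conditions: Zn dust (activated), LiCl, THF, 45 °C; then Pd(PPh3)4 (10 mol%), CO (3 atm), THF/N-methylpyrrolidone, 60 °C, 0.01 M
Reagents that add atoms: carbon monoxide, [C-]#[O+]
Why: Zinc should insert only into the C11–I bond, since the furyl C–Br bond is inert to Zn/LiCl, and alkylzinc iodide 27 cannot β-eliminate because C9 is quaternary. Oxidative addition of zerovalent palladium at C13–Br, migratory insertion of CO to a 3-furoyl complex of divalent palladium, transfer of the neopentyl group from zinc and reductive elimination should then form C13–C12 and C12–C11. The closest known reaction type is the intermolecular palladium-catalysed carbonylative Negishi coupling of alkylzinc iodides with aryl halides, of which this is the ring-closing variant. Ring C, seven-membered, closes by C(acyl)–C(sp3) reductive elimination from an eight-membered acyl(alkyl)palladacycle, made easy because the C1–furyl and C9–C11 bonds are both equatorial and gauche on the trans-decalin. No stereocentre is formed. The step needs carbonylative rather than direct six-ring coupling, which should be secured by CO pressure, fast CO insertion into the electron-rich furyl–palladium bond and slow transmetalation of the hindered neopentylzinc; acetate, lactone and silyl ether are inert to the organozinc.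

Step 17
Reactants: 28 trimethylsilyl ether of the target
Product: 29 CNP0329797.2
Conditions: HF·pyridine, pyridine/THF, 0 °C
Reagents that add atoms: none
Why: fluoride-mediated desilylation of the tertiary trimethylsilyl ether under buffered conditions that should leave the acetate, the lactone and the furyl ketone intact.

**Compound list**

1 | 2-acetylfuran | CC(=O)c1ccco1 | starting material
2 | diethyl [2-(methoxy(methyl)amino)-2-oxoethyl]phosphonate | CCOP(=O)(CC(=O)N(C)OC)OCC | starting material
3 | (E)-3-(furan-2-yl)-N-methoxy-N-methylbut-2-enamide | CON(C)C(=O)/C=C(\C)c1ccco1 | intermediate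
4 | (E)-4-(furan-2-yl)pent-3-en-2-one | CC(=O)/C=C(\C)c1ccco1 | intermediate
5 | (R,E)-4-(furan-2-yl)pent-3-en-2-ol | C[C@@H](O)/C=C(\C)c1ccco1 | intermediate
6 | (R,E)-4-(furan-2-yl)pent-3-en-2-yl propanoate | CCC(=O)O[C@H](C)/C=C(\C)c1ccco1 | intermediate
7 | (E)-trimethylsilyl ketene acetal of 6 (methyl cis to the allyloxy oxygen) | C/C=C(/O[Si](C)(C)C)O[C@H](C)/C=C(\C)c1ccco1 | intermediate (not isolated)
8 | trimethylsilyl (2S,3S,E)-3-(furan-2-yl)-2,3-dimethylhex-4-enoate | C/C=C/[C@](C)(c1ccco1)[C@H](C)C(=O)O[Si](C)(C)C | intermediate (not isolated)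
9 | (2S,3S,E)-3-(furan-2-yl)-2,3-dimethylhex-4-enoic acid | C/C=C/[C@](C)(c1ccco1)[C@H](C)C(=O)O | intermediate
10 | (3S,4S,E)-4-(furan-2-yl)-3,4-dimethylhept-5-en-2-one | C/C=C/[C@](C)(c1ccco1)[C@H](C)C(C)=O | intermediate
11 | 4-bromofuran-2(5H)-one | O=C1C=C(Br)CO1 | starting material
12 | trimethylsilyl enol ether of 10 at the methyl group (2-silyloxyhepta-1,5-diene) | C/C=C/[C@](C)(c1ccco1)[C@H](C)C(=C)O[Si](C)(C)C | intermediate (not isolated)
13 | 4-[(3S,4S,E)-4-(furan-2-yl)-3,4-dimethyl-2-oxohept-5-en-1-yl]furan-2(5H)-one | C/C=C/[C@](C)(c1ccco1)[C@H](C)C(=O)CC1=CC(=O)OC1 | intermediate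
14 | oxa-bridged cycloadduct: oxygen bridge C3–O–C10 on the β face, C1=C2, lactone (C18, C19) endo on the α face, C7 ketone, 8α-methyl, 9α-methyl, 9β-(E)-propenyl | C/C=C/[C@@]1(C)[C@H](C)C(=O)C[C@@]2(COC3=O)[C@H]3[C@@H]4C=C[C@]12O4 | intermediate (not isolated)
15 | trans-fused 10β-hydroxy-7-oxo dienolide: ring A C1=C2 and C3=C4, γ-lactone C18(=O)–O–C19 (C19 α on C5), 8α-methyl, 9α-methyl, 9β-(E)-propenyl | C/C=C/[C@@]1(C)[C@H](C)C(=O)C[C@@]2(COC3=O)C3=CC=C[C@]12O | intermediate
16 | 7α,10β-dihydroxy dienolide (as 15 with axial 7α-OH) | C/C=C/[C@@]1(C)[C@H](C)[C@H](O)C[C@@]2(COC3=O)C3=CC=C[C@]12O | intermediate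
17 | 3-bromofuran | Brc1ccoc1 | starting material
18 | (3-bromofuran-2-yl)magnesium chloride (LiCl complex) | Cl[Mg]c1occc1Br | intermediate (not isolated)
19 | deconjugated lactone: 1β-(3-bromofuran-2-yl), C2=C3, C4–H of undefined configuration, 7α,10β-diol | C/C=C/[C@@]1(C)[C@H](C)[C@H](O)C[C@@]2(COC3=O)C3C=C[C@@H](c3occc3Br)[C@]12O | intermediate (not isolated)
20 | 1β-(3-bromofuran-2-yl)-7α,10β-dihydroxy enolide (C3=C4 conjugated with the lactone) | C/C=C/[C@@]1(C)[C@H](C)[C@H](O)C[C@@]2(COC3=O)C3=CC[C@@H](c3occc3Br)[C@]12O | intermediate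
21 | 7α-acetate of 20 | C/C=C/[C@@]1(C)[C@H](C)[C@H](OC(C)=O)C[C@@]2(COC3=O)C3=CC[C@@H](c3occc3Br)[C@]12O | intermediate
22 | 10β-trimethylsilyl ether of 21 | C/C=C/[C@@]1(C)[C@H](C)[C@H](OC(C)=O)C[C@@]2(COC3=O)C3=CC[C@@H](c3occc3Br)[C@]12O[Si](C)(C)C | intermediate
23 | vicinal diol from the propenyl group of 22 (both new carbinol centres undefined) | CC(O)C(O)[C@@]1(C)[C@H](C)[C@H](OC(C)=O)C[C@@]2(COC3=O)C3=CC[C@@H](c3occc3Br)[C@]12O[Si](C)(C)C | intermediate (not isolated)
24 | C11 aldehyde (formyl group β on C9) | O=C[C@@]1(C)[C@H](C)[C@H](OC(C)=O)C[C@@]2(COC3=O)C3=CC[C@@H](c3occc3Br)[C@]12O[Si](C)(C)C | intermediate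
25 | C11 primary alcohol | OC[C@@]1(C)[C@H](C)[C@H](OC(C)=O)C[C@@]2(COC3=O)C3=CC[C@@H](c3occc3Br)[C@]12O[Si](C)(C)C | intermediate
26 | C11 neopentyl iodide with 1β-(3-bromofuran-2-yl), 7α-OAc and 10β-OSiMe3 (key-step precursor) | IC[C@@]1(C)[C@H](C)[C@H](OC(C)=O)C[C@@]2(COC3=O)C3=CC[C@@H](c3occc3Br)[C@]12O[Si](C)(C)C | intermediate
27 | alkylzinc iodide from 26 | I[Zn]C[C@@]1(C)[C@H](C)[C@H](OC(C)=O)C[C@@]2(COC3=O)C3=CC[C@@H](c3occc3Br)[C@]12O[Si](C)(C)C | intermediate (not isolated)
28 | 10β-trimethylsilyl ether of the target (ring C closed) | CC(=O)O[C@@H]1C[C@@]23COC(=O)C2=CC[C@H]2c4occc4C(=O)C[C@@](C)([C@@H]1C)[C@@]23O[Si](C)(C)C | intermediate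
29 | CNP0329797.2 | CC(=O)O[C@@H]1C[C@@]23COC(=O)C2=CC[C@H]2c4occc4C(=O)C[C@@](C)([C@@H]1C)[C@@]23O | target

**Step count**

Total step count: 17. Longest linear sequence: 17 steps, from 2-acetylfuran 1.

**Steps most likely to fail**

Step 10. The aryl transfer may escape control by the alkoxide: the Grignard reagent may add to the lactone carbonyl, or the aryl group may enter from the α face anti to the C10 oxygen. The fallback uses known chemistry and sets out from 16 and 17. Lithiation of 17 at C2 (LiN(i-Pr)2, THF, −78 °C) and quenching with 2-isopropoxy-4,4,5,5-tetramethyl-1,3,2-dioxaborolane should give 2-(3-bromofuran-2-yl)-4,4,5,5-tetramethyl-1,3,2-dioxaborolane F1. Rhodium-catalysed 1,6-addition of F1 to dienolide 16 ([RhCl(C2H4)2]2, a chiral 2,5-diarylbicyclo[2.2.2]octa-2,5-diene ligand, aq. KOH, 1,4-dioxane, 40 °C) is an established reaction of arylboron reagents with 2,4-dienoates. It tolerates the lactone and puts the face of attack under catalyst control, the ligand enantiomer being chosen for β-face delivery. Brief treatment with 1,8-diazabicyclo[5.4.0]undec-7-ene conjugates the lactone and the sequence returns to the route at 20.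

Step 16. Ring closure may occur without uptake of CO (direct coupling to a six-membered ring), the carbon–zinc bond may be protonated, or oxidative addition at the electron-rich bromofuran may be too slow. The fallback sets out from aldehyde 24. Pinnick oxidation (NaClO2, NaH2PO4, 2-methylbut-2-ene, t-BuOH/H2O) should give the C11 carboxylic acid F2. Coupling with MeNH(OMe)·HCl (1-ethyl-3-(3-dimethylaminopropyl)carbodiimide, i-Pr2NEt, CH2Cl2) gives the N-methoxy-N-methylamide F3. Bromine–lithium exchange at furan C3 (n-BuLi, THF, −100 °C) followed by intramolecular acyl substitution (Parham cyclisation) closes ring C and returns to the route at 28.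

Step 8. The cycloaddition may fail to join the two fully substituted carbons, or cycloreversion may outrun the opening of the bridge. The fallback sets out from ketone 10 through its silyl enol ether 12. Coupling of 12 with bromomaleic anhydride under the palladium/tin conditions of step 7 should give 3-[(3S,4S,E)-4-(furan-2-yl)-3,4-dimethyl-2-oxohept-5-en-1-yl]furan-2,5-dione F4. Its much more reactive dienophile should add to the furan at ambient pressure (toluene, 25–40 °C) to give the oxa-bridged cycloadduct anhydride F5. Et3N opens the bridge to the 10β-hydroxy-7-oxo dienoic anhydride F6. NaBH4 (THF/MeOH, 0 °C) then reduces the C7 ketone and, regioselectively, the non-conjugated anhydride carbonyl attached to quaternary C5. Acidic work-up lactonises and returns to the route at 16.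

Further compounds
F1 | step 10 | 2-(3-bromofuran-2-yl)-4,4,5,5-tetramethyl-1,3,2-dioxaborolane | CC1(C)OB(OC1(C)C)c1occc1Br
F2 | step 16 | C11 carboxylic acid (from aldehyde 24) | OC(=O)[C@@]1(C)[C@H](C)[C@H](OC(C)=O)C[C@@]2(COC3=O)C3=CC[C@@H](c3occc3Br)[C@]12O[Si](C)(C)C
F3 | step 16 | C11 N-methoxy-N-methylamide | CON(C)C(=O)[C@@]1(C)[C@H](C)[C@H](OC(C)=O)C[C@@]2(COC3=O)C3=CC[C@@H](c3occc3Br)[C@]12O[Si](C)(C)C
F4 | step 8 | 3-[(3S,4S,E)-4-(furan-2-yl)-3,4-dimethyl-2-oxohept-5-en-1-yl]furan-2,5-dione | C/C=C/[C@](C)(c1ccco1)[C@H](C)C(=O)CC1=CC(=O)OC1=O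
F5 | step 8 | oxa-bridged cycloadduct anhydride | C/C=C/[C@@]1(C)[C@H](C)C(=O)C[C@@]2(C(=O)OC3=O)[C@H]3[C@@H]4C=C[C@]12O4
F6 | step 8 | 10β-hydroxy-7-oxo dienoic anhydride | C/C=C/[C@@]1(C)[C@H](C)C(=O)C[C@@]2(C(=O)OC3=O)C3=CC=C[C@]12O
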